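**Plan**

- Retrosynthesis: the 3α,4β-diol goes back to a C3=C4 alkene and the benzoate to a silyl ether. Ring A is then taken back to a cross-conjugated 1,4-dien-3-one, the C9–C10 bond of ring B is cut to a phenol with a 4-bromobutyl chain, and C6–C7 is cut to an aryl aldehyde and an (E)-γ-isopropylallyl boronate.
- Enabling feature: in ring A the quaternary C10 (with its methyl) is para and C4 (with its methyl) is ortho to the C3 oxygen, and C9 of ring B is four atoms from C5. Ring A is therefore a masked 3-substituted 2,4-dimethylphenol whose para carbon can be alkylated by C9.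
- Forward order: ring A is bought as an arene, the C6–C9 chain is joined by allylboration, ring B closes in the dearomatising para-alkylation, and ring A is then reduced and oxidised to the target pattern.
- Stereochemistry: C6 and C7 come from a catalyst-controlled anti allylboration; C10 from C6 through allylic strain in a chair-like closure; C5 from suprafacial hydrogen delivery in a diazene retro-ene step; C3 and C4 from α-epoxidation and trans-diaxial opening.

Key step: step 9

Remark: bicyclic compounds carry eudesmane numbering (ring A = C1–C5, C10; ring B = C5–C10; methyl groups on C4 and C10; isopropyl on C7); β is the face of the C10 methyl group. TBS = tert-butyldimethylsilyl; Bpin = 4,4,5,5-tetramethyl-1,3,2-dioxaborolan-2-yl.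

Remark: (R)-TRIP, 3,3′-bis(2,4,6-triisopropylphenyl)-1,1′-binaphthyl-2,2′-diyl hydrogen phosphate, is assumed to direct the allyl group to the Re face of aldehyde 2 as it does with other aryl aldehydes; if this hindered aldehyde responds in the opposite sense, (S)-TRIP is used.

**Route**

Step 1
Reactants: 1 2,6-dimethylbenzaldehyde
Product: 2 3-bromo-2,6-dimethylbenzaldehyde
Conditions: Br2 (1.05 equiv), AlCl3 (2.2 equiv), CH2Cl2, 0 °C → rt
Reagents that add atoms: bromine, BrBr
Why: Electrophilic aromatic bromination of the AlCl3-complexed aldehyde, in which both methyl groups (ortho/para) and the formyl group (meta) direct to the same carbon, so one monobromide is expected.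

Step 2
Reactants: 3 3-methylbut-1-yne
Product: 4 (E)-4,4,5,5-tetramethyl-2-(3-methylbut-1-en-1-yl)-1,3,2-dioxaborolane
Conditions: HBpin (1.05 equiv), Cp2Zr(H)Cl (5 mol %), Et3N (10 mol %), neat, sealed tube, 60 °C
Reagents that add atoms: pinacolborane, [H]B1OC(C)(C)C(C)(C)O1
Why: Zirconium-catalysed syn hydroboration of a terminal alkyne puts boron on the terminal carbon and should give only the (E)-alkenylboronate.

Step 3
Reactants: 4 (E)-4,4,5,5-tetramethyl-2-(3-methylbut-1-en-1-yl)-1,3,2-dioxaborolane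
Product: 6 (E)-4,4,5,5-tetramethyl-2-(4-methylpent-2-en-1-yl)-1,3,2-dioxaborolane, via lithium chloromethyl borate complex 5 (not isolated)
Conditions: BrCH2Cl (1.5 equiv), n-BuLi (1.3 equiv), THF, −78 °C → rt
Reagents that add atoms: bromochloromethane, ClCBr
Why: Matteson homologation, in which chloromethyllithium made in situ adds to boron and the alkenyl group migrates to carbon with loss of chloride, inserts one CH2 and keeps the E geometry.

Step 4
Reactants: 2 3-bromo-2,6-dimethylbenzaldehyde; 6 (E)-4,4,5,5-tetramethyl-2-(4-methylpent-2-en-1-yl)-1,3,2-dioxaborolane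
Product: 8 (1R,2R)-1-(3-bromo-2,6-dimethylphenyl)-2-(propan-2-yl)but-3-en-1-ol, via pinacol borate ester 7 (not isolated)
Conditions: (R)-TRIP (5 mol %), 4 Å MS, toluene, −30 °C → rt; aq. NaHCO3 work-up
Reagents that add atoms: none
Why: Chiral phosphoric acid-catalysed allylboration through a closed chair (Zimmerman–Traxler) transition state, in which the (E)-boronate places the isopropyl group equatorial to give the anti adduct and the catalyst selects the Re face of the aldehyde, should set both C6 and C7 as (1R,2R).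

Step 5
Reactants: 8 (1R,2R)-1-(3-bromo-2,6-dimethylphenyl)-2-(propan-2-yl)but-3-en-1-ol
Product: 9 {[(1R,2R)-1-(3-bromo-2,6-dimethylphenyl)-2-(propan-2-yl)but-3-en-1-yl]oxy}(tert-butyl)dimethylsilane
Conditions: TBSOTf (1.5 equiv), 2,6-lutidine (2.5 equiv), CH2Cl2, 0 °C → rt
Reagents that add atoms: tert-butyldimethylsilyl trifluoromethanesulfonate, CC(C)(C)[Si](C)(C)OS(=O)(=O)C(F)(F)F
Why: Silylation of a hindered secondary benzylic alcohol with the silyl triflate, which protects the C6 oxygen as a base-stable ether without touching a stereocentre.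

Step 6
Reactants: 9 {[(1R,2R)-1-(3-bromo-2,6-dimethylphenyl)-2-(propan-2-yl)but-3-en-1-yl]oxy}(tert-butyl)dimethylsilane
Product: 12 3-[(1R,2R)-1-(TBSO)-2-(propan-2-yl)but-3-en-1-yl]-2,4-dimethylphenol, via aryllithium 10 (not isolated), via lithium aryltrimethoxyborate 11 (not isolated)
Conditions: n-BuLi (1.1 equiv), THF, −78 °C; B(OMe)3 (1.5 equiv), −78 → 0 °C; then 30% H2O2, aq. NaOH, 0 °C → rt
Reagents that add atoms: hydrogen peroxide, OO
Why: Bromine–lithium exchange, borylation and oxidative aryl migration from boron to oxygen (ipso-hydroxylation) turn C–Br into the phenol under conditions that leave the terminal alkene and the silyl ether alone.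

Step 7
Reactants: 12 3-[(1R,2R)-1-(TBSO)-2-(propan-2-yl)but-3-en-1-yl]-2,4-dimethylphenol
Product: 14 3-[(1R,2S)-1-(TBSO)-4-hydroxy-2-(propan-2-yl)butyl]-2,4-dimethylphenol, via B-alkyl-9-BBN adduct 13 (not isolated)
Conditions: 9-BBN (2.5 equiv), THF, 0 → 40 °C; then aq. NaOH, 30% H2O2, 0 °C → rt
Reagents that add atoms: hydrogen peroxide, OO
Why: Anti-Markovnikov hydroboration of the monosubstituted alkene with 9-BBN and alkaline peroxide oxidation should give the primary alcohol at C9, the extra borane covering the phenolic O–H, which is set free again on oxidation.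

Step 8
Reactants: 14 3-[(1R,2S)-1-(TBSO)-4-hydroxy-2-(propan-2-yl)butyl]-2,4-dimethylphenol
Product: 15 3-[(1R,2S)-4-bromo-1-(TBSO)-2-(propan-2-yl)butyl]-2,4-dimethylphenol
Conditions: CBr4 (1.3 equiv), PPh3 (1.4 equiv), CH2Cl2, 0 °C
Reagents that add atoms: carbon tetrabromide, BrC(Br)(Br)Br
Why: The Appel reaction converts only the aliphatic hydroxyl group, because an aryloxyphosphonium ion cannot be displaced at an sp2 carbon, so the primary bromide is obtained with the phenol free and no protecting group is needed.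

Step 9
Reactants: 15 3-[(1R,2S)-4-bromo-1-(TBSO)-2-(propan-2-yl)butyl]-2,4-dimethylphenol
Product: 17 6β-(TBSO)eudesma-1,4-dien-3-one, via potassium phenoxide 16 (not isolated)
Conditions: KOt-Bu (1.0 equiv), 18-crown-6 (1.1 equiv), t-BuOH/THF (4:1), 0.01 M, 70 °C
Reagents that add atoms: none
Why: Deprotonation gives phenoxide 16, whose para carbon C10 (the methyl-bearing carbon next to the chain-bearing C5) displaces bromide from the primary C9 by SN2, forming C9–C10 and dearomatising ring A to a 4,4-disubstituted cyclohexa-2,5-dienone that cannot re-aromatise; the closest known reaction type is the intramolecular para-C-alkylation of phenoxides (Ar2-6 participation) that gives fused cyclohexadienones. Ring B (C5–C6–C7–C8–C9–C10) closes in the 6-exo-tet mode. The new stereocentre C10 is controlled by C6: allylic 1,3-strain with the C4 methyl keeps the C6–H bond in the arene plane, so the closure runs through a chair with the silyloxy group axial and the C7 isopropyl group equatorial, C9 reaches C10 from the α face and the C10 methyl ends up β, cis to the C6 oxygen. The step needs alkylation at the para carbon C10 and not at oxygen or at the ortho carbon C4: O-alkylation would need a meta-bridged medium ring, and attack through C4 should be disfavoured because the para carbon carries the larger HOMO coefficient, because C4 leads to the less stable linearly conjugated 2,4-dienone, and because the C4 methyl is buttressed by the oxygen so that the small C6–H eclipses it and the chain lies over C10. Crown-sequestered potassium in a hydrogen-bonding solvent removes the cation-assisted delivery that favours ortho attack, exactly one equivalent of base leaves no free alkoxide for E2 at C9, the soft bromide favours attack by carbon, and high dilution suppresses intermolecular alkylation.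

Step 10
Reactants: 17 6β-(TBSO)eudesma-1,4-dien-3-one
Product: 18 6β-(TBSO)eudesm-4-en-3-one
Conditions: H2 (1 atm), RhCl(PPh3)3 (10 mol %), toluene/EtOH (1:1), rt
Reagents that add atoms: none
Why: Homogeneous rhodium-catalysed hydrogenation should reduce the disubstituted C1=C2 bond of the cross-conjugated dienone and leave the tetrasubstituted C4=C5 bond, as it does with steroidal 1,4-dien-3-ones.

Step 11
Reactants: 18 6β-(TBSO)eudesm-4-en-3-one
Product: 19 6β-(TBSO)eudesm-4-en-3β-ol
Conditions: NaBH4 (1.2 equiv), CeCl3·7H2O (1.2 equiv), MeOH, −40 → 0 °C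
Reagents that add atoms: none
Why: Luche 1,2-reduction, with hydride entering axially from the α face anti to the C10 methyl group, should give the pseudo-equatorial 3β-alcohol.

Step 12
Reactants: 19 6β-(TBSO)eudesm-4-en-3β-ol
Product: 22 6β-(TBSO)-5α-eudesm-3-ene, via Mitsunobu hydrazone adduct 20 (not isolated), via allylic diazene 21 (not isolated)
Conditions: IPNBSH (N-isopropylidene-N′-2-nitrobenzenesulfonyl hydrazine, 1.5 equiv), PPh3 (1.5 equiv), DEAD (1.5 equiv), THF, 0 °C → rt; then CF3CH2OH/H2O (1:1), rt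
Reagents that add atoms: none
Why: Reductive 1,3-transposition of the allylic alcohol: Mitsunobu displacement inverts C3 (3β-O to 3α-N), hydrolysis of the hydrazone and loss of sulfinic acid give the allylic diazene, and its retro-ene loss of N2 delivers hydrogen suprafacially to the α face of C5, which sets the trans ring fusion and moves the double bond to C3=C4 without a carbanion at C5 that could expel the 6β-silyloxy group.

Step 13
Reactants: 22 6β-(TBSO)-5α-eudesm-3-ene
Product: 23 5α-eudesm-3-en-6β-ol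
Conditions: TBAF (3 equiv), THF, 60 °C
Reagents that add atoms: none
Why: Fluoride-mediated desilylation, with heating for the hindered axial ether, frees the C6 hydroxyl group while the alkene is inert.

Step 14
Reactants: 23 5α-eudesm-3-en-6β-ol
Product: 24 5α-eudesm-3-en-6β-yl benzoate
Conditions: BzCl (2 equiv), DMAP (0.5 equiv), pyridine, 60 °C
Reagents that add atoms: benzoyl chloride, O=C(Cl)c1ccccc1
Why: DMAP-catalysed acylation of the only hydroxyl group installs the benzoate at C6 before the diol exists, so no hydroxyl groups have to be told apart later.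

Step 15
Reactants: 24 5α-eudesm-3-en-6β-yl benzoate
Product: 25 3α,4α-epoxy-5α-eudesman-6β-yl benzoate
Conditions: mCPBA (1.2 equiv), NaHCO3, CH2Cl2, 0 °C
Reagents that add atoms: 3-chloroperbenzoic acid, OOC(=O)c1cccc(Cl)c1
Why: Prilezhaev epoxidation should occur from the α face, since the β face of the C3=C4 bond is screened by the axial C10 methyl and the axial 6β-benzoate.

Step 16
Reactants: 25 3α,4α-epoxy-5α-eudesman-6β-yl benzoate
Product: 26 3α,4β-dihydroxy-5α-eudesman-6β-yl benzoate (CNP0187831.1)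
Conditions: HClO4 (0.1 M aq., cat.), THF/H2O (3:1), 0 °C → rt
Reagents that add atoms: water, O
Why: Acid-catalysed trans-diaxial (Fürst–Plattner) epoxide opening, in which water attacks the tertiary C4 from the β face with inversion (favoured by both the diaxial rule and the charge on the more substituted carbon) while the C3–O bond stays α, should give the 3α,4β-diol; if the axial 6β-benzoate carbonyl captures C4 first, the 1,3-dioxan-2-ylium ion delivers oxygen to the same face and its hydrolysis should return the less hindered secondary benzoate.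

**Compound list**

1 | 2,6-dimethylbenzaldehyde | Cc1cccc(C)c1C=O | starting material
2 | 3-bromo-2,6-dimethylbenzaldehyde | Cc1ccc(Br)c(C)c1C=O | intermediate
3 | 3-methylbut-1-yne | CC(C)C#C | starting material
4 | (E)-4,4,5,5-tetramethyl-2-(3-methylbut-1-en-1-yl)-1,3,2-dioxaborolane | CC(C)/C=C/B1OC(C)(C)C(C)(C)O1 | intermediate
5 | lithium (chloromethyl)[(E)-3-methylbut-1-en-1-yl](pinacolato)borate | [Li+].CC(C)/C=C/[B-]1(CCl)OC(C)(C)C(C)(C)O1 | intermediate
6 | (E)-4,4,5,5-tetramethyl-2-(4-methylpent-2-en-1-yl)-1,3,2-dioxaborolane | CC(C)/C=C/CB1OC(C)(C)C(C)(C)O1 | intermediate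
7 | 2-{[(1R,2R)-1-(3-bromo-2,6-dimethylphenyl)-2-(propan-2-yl)but-3-en-1-yl]oxy}-4,4,5,5-tetramethyl-1,3,2-dioxaborolane | CC(C)[C@H](C=C)[C@@H](OB1OC(C)(C)C(C)(C)O1)c1c(C)ccc(Br)c1C | intermediate
8 | (1R,2R)-1-(3-bromo-2,6-dimethylphenyl)-2-(propan-2-yl)but-3-en-1-ol (anti) | CC(C)[C@H](C=C)[C@@H](O)c1c(C)ccc(Br)c1C | intermediate
9 | {[(1R,2R)-1-(3-bromo-2,6-dimethylphenyl)-2-(propan-2-yl)but-3-en-1-yl]oxy}(tert-butyl)dimethylsilane | CC(C)[C@H](C=C)[C@@H](O[Si](C)(C)C(C)(C)C)c1c(C)ccc(Br)c1C | intermediate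
10 | {3-[(1R,2R)-1-(TBSO)-2-(propan-2-yl)but-3-en-1-yl]-2,4-dimethylphenyl}lithium | CC(C)[C@H](C=C)[C@@H](O[Si](C)(C)C(C)(C)C)c1c(C)ccc([Li])c1C | intermediate
11 | lithium trimethoxy{3-[(1R,2R)-1-(TBSO)-2-(propan-2-yl)but-3-en-1-yl]-2,4-dimethylphenyl}borate | CC(C)[C@H](C=C)[C@@H](O[Si](C)(C)C(C)(C)C)c1c(C)ccc([B-](OC)(OC)OC)c1C.[Li+] | intermediate
12 | 3-[(1R,2R)-1-(TBSO)-2-(propan-2-yl)but-3-en-1-yl]-2,4-dimethylphenol | CC(C)[C@H](C=C)[C@@H](O[Si](C)(C)C(C)(C)C)c1c(C)ccc(O)c1C | intermediate
13 | 3-[(1R,2S)-4-(9-borabicyclo[3.3.1]nonan-9-yl)-1-(TBSO)-2-(propan-2-yl)butyl]-2,4-dimethylphenol | CC(C)[C@H](CCB1C2CCCC1CCC2)[C@@H](O[Si](C)(C)C(C)(C)C)c1c(C)ccc(O)c1C | intermediate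
14 | 3-[(1R,2S)-1-(TBSO)-4-hydroxy-2-(propan-2-yl)butyl]-2,4-dimethylphenol | CC(C)[C@H](CCO)[C@@H](O[Si](C)(C)C(C)(C)C)c1c(C)ccc(O)c1C | intermediate
15 | 3-[(1R,2S)-4-bromo-1-(TBSO)-2-(propan-2-yl)butyl]-2,4-dimethylphenol | CC(C)[C@H](CCBr)[C@@H](O[Si](C)(C)C(C)(C)C)c1c(C)ccc(O)c1C | intermediate
16 | potassium 3-[(1R,2S)-4-bromo-1-(TBSO)-2-(propan-2-yl)butyl]-2,4-dimethylphenoxide | [K+].CC(C)[C@H](CCBr)[C@@H](O[Si](C)(C)C(C)(C)C)c1c(C)ccc([O-])c1C | intermediate
17 | 6β-(TBSO)eudesma-1,4-dien-3-one (7β-isopropyl, 10β-methyl) | CC(C)[C@@H]1CC[C@@]2(C)C=CC(=O)C(C)=C2[C@@H]1O[Si](C)(C)C(C)(C)C | intermediate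
18 | 6β-(TBSO)eudesm-4-en-3-one | CC(C)[C@@H]1CC[C@@]2(C)CCC(=O)C(C)=C2[C@@H]1O[Si](C)(C)C(C)(C)C | intermediate
19 | 6β-(TBSO)eudesm-4-en-3β-ol | CC(C)[C@@H]1CC[C@@]2(C)CC[C@H](O)C(C)=C2[C@@H]1O[Si](C)(C)C(C)(C)C | intermediate
20 | N-[6β-(TBSO)eudesm-4-en-3α-yl]-2-nitro-N′-(propan-2-ylidene)benzenesulfonohydrazide | CC(C)[C@@H]1CC[C@@]2(C)CC[C@@H](N(N=C(C)C)S(=O)(=O)c3ccccc3[N+](=O)[O-])C(C)=C2[C@@H]1O[Si](C)(C)C(C)(C)C | intermediate
21 | 3α-diazenyl-6β-(TBSO)eudesm-4-ene | CC(C)[C@@H]1CC[C@@]2(C)CC[C@@H](N=N)C(C)=C2[C@@H]1O[Si](C)(C)C(C)(C)C | intermediate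
22 | 6β-(TBSO)-5α-eudesm-3-ene | CC(C)[C@@H]1CC[C@@]2(C)CCC=C(C)[C@@H]2[C@@H]1O[Si](C)(C)C(C)(C)C | intermediate
23 | 5α-eudesm-3-en-6β-ol | CC(C)[C@@H]1CC[C@@]2(C)CCC=C(C)[C@@H]2[C@@H]1O | intermediate
24 | 5α-eudesm-3-en-6β-yl benzoate | CC(C)[C@@H]1CC[C@@]2(C)CCC=C(C)[C@@H]2[C@@H]1OC(=O)c1ccccc1 | intermediate
25 | 3α,4α-epoxy-5α-eudesman-6β-yl benzoate | CC(C)[C@@H]1CC[C@@]2(C)CC[C@H]3O[C@@]3(C)[C@@H]2[C@@H]1OC(=O)c1ccccc1 | intermediate
26 | 3α,4β-dihydroxy-5α-eudesman-6β-yl benzoate (CNP0187831.1) | CC(C)[C@@H]1CC[C@@]2(C)CC[C@@H](O)[C@](C)(O)[C@@H]2[C@@H]1OC(=O)c1ccccc1 | target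

**Step count and risks**

Total steps: 16. Longest linear sequence: 15 steps (3 to 26 through steps 2–16); the arene branch from 1 is 14 steps.

Steps most likely to fail:

1. Step 9. The phenoxide may alkylate in part through the ortho carbon C4, which is reachable through a ring of the same size and would give the linearly conjugated 2,4-dienone skeleton; displacement of bromide by the silyl ether oxygen is a lesser leak. The fallback removes the ortho/para question by symmetry with a second phenolic oxygen. It sets out from 2 and comes back at 17.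
   - Aldehyde 2 would be brominated once more (Br2, AlCl3) to 3,5-dibromo-2,6-dimethylbenzaldehyde F1.
   - The chemistry of steps 4 and 5 with boronate 6 would then give (1R,2R)-1-(3,5-dibromo-2,6-dimethylphenyl)-2-(propan-2-yl)but-3-en-1-ol F2 and its TBS ether {[(1R,2R)-1-(3,5-dibromo-2,6-dimethylphenyl)-2-(propan-2-yl)but-3-en-1-yl]oxy}(tert-butyl)dimethylsilane F3.
   - Palladium-catalysed hydroxylation of both C–Br bonds (Pd2(dba)3, t-BuXPhos, KOH, dioxane/H2O, 100 °C) would give 5-[(1R,2R)-1-(TBSO)-2-(propan-2-yl)but-3-en-1-yl]-4,6-dimethylbenzene-1,3-diol F4.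
   - Hydroboration–oxidation and Appel bromination as in steps 7 and 8 would give 5-[(1R,2S)-1-(TBSO)-4-hydroxy-2-(propan-2-yl)butyl]-4,6-dimethylbenzene-1,3-diol F5 and 5-[(1R,2S)-4-bromo-1-(TBSO)-2-(propan-2-yl)butyl]-4,6-dimethylbenzene-1,3-diol F6.
   - In this resorcinol the two methyl-bearing carbons beside the chain are equivalent, each ortho to one oxygen and para to the other, so closure with KOt-Bu in t-BuOH can only lead to 6β-(TBSO)eudesm-4-ene-1,3-dione F7 (obtained enolised), under the same allylic-strain control of C10.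
   - Acid-catalysed enol ether formation (HC(OMe)3, MeOH, TsOH) at the oxygen remote from the quaternary C10 would give 3-methoxy-6β-(TBSO)eudesma-2,4-dien-1-one F8.
   - Stork–Danheiser reduction and hydrolysis (DIBAL-H, then dilute HCl) transposes the carbonyl to C3 and returns dienone 17.

2. Step 4. The di-ortho-substituted aldehyde may fit poorly into the catalyst pocket, so that addition is slow and the uncatalysed background reaction erodes the enantioselectivity. The fallback gives up catalyst control for a resolution. It sets out from 2 and 6 and comes back at 8. Uncatalysed allylboration (toluene, 80 °C) keeps the anti selectivity of the closed transition state and should give the racemate, that is 8 together with (1S,2S)-1-(3-bromo-2,6-dimethylphenyl)-2-(propan-2-yl)but-3-en-1-ol F9. The enantiomers would be separated by preparative chromatography on a chiral stationary phase, and 8 re-enters the route at step 5.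

3. Step 16. The benzoate may take part in the opening and end up on the tertiary oxygen O4 (acyl transfer through the dioxanylium ion), or be lost by hydrolysis. The fallback makes the diol before any acyl group is present. It sets out from 22 and comes back at 26.
   - Epoxidation of 22 with mCPBA would give 3α,4α-epoxy-6β-(TBSO)-5α-eudesmane F10.
   - The same perchloric acid hydrolysis would give 6β-(TBSO)-5α-eudesmane-3α,4β-diol F11.
   - Acylation of the secondary 3-hydroxyl group only (levulinic acid, DCC, DMAP) would give 6β-(TBSO)-4β-hydroxy-5α-eudesman-3α-yl 4-oxopentanoate F12.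
   - Desilylation with HF·pyridine would give 4β,6β-dihydroxy-5α-eudesman-3α-yl 4-oxopentanoate F13.
   - Benzoylation of the secondary 6-hydroxyl group (BzCl, DMAP, pyridine) would give 6β-benzoyloxy-4β-hydroxy-5α-eudesman-3α-yl 4-oxopentanoate F14.
   - Hydrazine acetate removes the levulinate without touching the benzoate and gives 26.

Further compounds

F1 | step 9 | 3,5-dibromo-2,6-dimethylbenzaldehyde | Cc1c(Br)cc(Br)c(C)c1C=O
F2 | step 9 | (1R,2R)-1-(3,5-dibromo-2,6-dimethylphenyl)-2-(propan-2-yl)but-3-en-1-ol | CC(C)[C@H](C=C)[C@@H](O)c1c(C)c(Br)cc(Br)c1C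
F3 | step 9 | {[(1R,2R)-1-(3,5-dibromo-2,6-dimethylphenyl)-2-(propan-2-yl)but-3-en-1-yl]oxy}(tert-butyl)dimethylsilane | CC(C)[C@H](C=C)[C@@H](O[Si](C)(C)C(C)(C)C)c1c(C)c(Br)cc(Br)c1C
F4 | step 9 | 5-[(1R,2R)-1-(TBSO)-2-(propan-2-yl)but-3-en-1-yl]-4,6-dimethylbenzene-1,3-diol | CC(C)[C@H](C=C)[C@@H](O[Si](C)(C)C(C)(C)C)c1c(C)c(O)cc(O)c1C
F5 | step 9 | 5-[(1R,2S)-1-(TBSO)-4-hydroxy-2-(propan-2-yl)butyl]-4,6-dimethylbenzene-1,3-diol | CC(C)[C@H](CCO)[C@@H](O[Si](C)(C)C(C)(C)C)c1c(C)c(O)cc(O)c1C
F6 | step 9 | 5-[(1R,2S)-4-bromo-1-(TBSO)-2-(propan-2-yl)butyl]-4,6-dimethylbenzene-1,3-diol | CC(C)[C@H](CCBr)[C@@H](O[Si](C)(C)C(C)(C)C)c1c(C)c(O)cc(O)c1C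
F7 | step 9 | 6β-(TBSO)eudesm-4-ene-1,3-dione | CC(C)[C@@H]1CC[C@@]2(C)C(=O)CC(=O)C(C)=C2[C@@H]1O[Si](C)(C)C(C)(C)C
F8 | step 9 | 3-methoxy-6β-(TBSO)eudesma-2,4-dien-1-one | CC(C)[C@@H]1CC[C@@]2(C)C(=O)C=C(OC)C(C)=C2[C@@H]1O[Si](C)(C)C(C)(C)C
F9 | step 4 | (1S,2S)-1-(3-bromo-2,6-dimethylphenyl)-2-(propan-2-yl)but-3-en-1-ol | CC(C)[C@@H](C=C)[C@H](O)c1c(C)ccc(Br)c1C
F10 | step 16 | 3α,4α-epoxy-6β-(TBSO)-5α-eudesmane | CC(C)[C@@H]1CC[C@@]2(C)CC[C@H]3O[C@@]3(C)[C@@H]2[C@@H]1O[Si](C)(C)C(C)(C)C
F11 | step 16 | 6β-(TBSO)-5α-eudesmane-3α,4β-diol | CC(C)[C@@H]1CC[C@@]2(C)CC[C@@H](O)[C@](C)(O)[C@@H]2[C@@H]1O[Si](C)(C)C(C)(C)C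
F12 | step 16 | 6β-(TBSO)-4β-hydroxy-5α-eudesman-3α-yl 4-oxopentanoate | CC(C)[C@@H]1CC[C@@]2(C)CC[C@@H](OC(=O)CCC(C)=O)[C@](C)(O)[C@@H]2[C@@H]1O[Si](C)(C)C(C)(C)C
F13 | step 16 | 4β,6β-dihydroxy-5α-eudesman-3α-yl 4-oxopentanoate | CC(C)[C@@H]1CC[C@@]2(C)CC[C@@H](OC(=O)CCC(C)=O)[C@](C)(O)[C@@H]2[C@@H]1O
F14 | step 16 | 6β-benzoyloxy-4β-hydroxy-5α-eudesman-3α-yl 4-oxopentanoate | CC(C)[C@@H]1CC[C@@]2(C)CC[C@@H](OC(=O)CCC(C)=O)[C@](C)(O)[C@@H]2[C@@H]1OC(=O)c1ccccc1
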